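**Retrosynthetic overview**

1. Kanzonol L is traced back to its tris(methoxymethyl) ether 22, and the C2=C3 alkene of 22 to loss of water from the racemic 3-hydroxyisoflavanone 20.
2. Pyranone ring C of 20 is cut at C3–C4 (carbene-catalysed intramolecular benzoin, the ring A formyl carbon acting as acyl anion toward an aryl ketone) and at O1–C2 (phenol alkylation by a bromoketone), giving aldehyde 6 and bromoketone 16.
3. The strategy rests on ring C: C4 sits on the hexasubstituted ring A between O1 and the 5-oxygen, which are equivalent in a symmetrical phloroglucinol aldehyde, and C3 carries C8 of the chromene, next to the pyran oxygen. C4 is therefore bought as a formyl carbon and the C3–aryl bond as an acetophenone, so no regiochemical question and no hindered aryl–metal coupling arises.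
4. Aldehyde 6 comes from 2,4,6-trihydroxybenzaldehyde by double C-prenylation and bis-protection; bromoketone 16 comes from 2,4-dihydroxyacetophenone by propargyl ether Claisen rearrangement/electrocyclisation and α-bromination.
5. Ring order: rings A and B are purchased arenes, the dimethylpyran ring is fused to ring B first, and ring C is closed last and made aromatic by dehydration.

Key step: step 9

Remark: the target has no stereocentre; the stereocentres of 11, 19 and 20 are racemic or undefined and are all erased, and unnumbered reagents are taken as commercial.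

**Route**

Step 1
Reactants: 1 2,4,6-trihydroxybenzaldehyde; 2 prenyl bromide (two equivalents)
Product: 4 2,4,6-trihydroxy-3,5-bis(3-methylbut-2-enyl)benzaldehyde, via monoprenyl aldehyde 3 (not isolated)
Conditions: KOH (10% aq), 0 °C to rt; then 1 M HCl
Reagents that add atoms: none
Why: Phenoxide C-alkylation of the phloroglucinol nucleus, whose oxygens are solvated by water, should place one prenyl group on each of the two equivalent free ring carbons, the monoprenyl compound reacting on at the remaining free carbon.

Step 2
Reactants: 4 2,4,6-trihydroxy-3,5-bis(3-methylbut-2-enyl)benzaldehyde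
Product: 6 2-hydroxy-4,6-bis(methoxymethoxy)-3,5-bis(3-methylbut-2-enyl)benzaldehyde, via para-MOM ether 5 (not isolated)
Conditions: MOMCl (2.2 equiv), i-Pr2NEt, CH2Cl2, 0 °C to rt
Reagents that add atoms: chloromethyl methyl ether, COCCl
Why: O-alkylation with MOMCl should cap the non-chelated para hydroxyl and then one of the two equivalent ortho hydroxyls, while the last ortho hydroxyl, hydrogen-bonded to the formyl oxygen, is the least nucleophilic and stays free at this stoichiometry.

Step 3
Reactants: 7 2,4-dihydroxyacetophenone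
Product: 8 2-hydroxy-4-(methoxymethoxy)acetophenone
Conditions: MOMCl (1.1 equiv), K2CO3, acetone, 0 °C to rt
Reagents that add atoms: chloromethyl methyl ether, COCCl
Why: Selective Williamson-type O-alkylation, since the 4-hydroxyl is the more acidic and is not hydrogen-bonded to the acetyl group.

Step 4
Reactants: 8 2-hydroxy-4-(methoxymethoxy)acetophenone; 9 3-chloro-3-methylbut-1-yne
Product: 10 4-(methoxymethoxy)-2-(2-methylbut-3-yn-2-yloxy)acetophenone
Conditions: DBU, CuCl2·2H2O (cat.), MeCN, 0 °C to rt
Reagents that add atoms: none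
Why: Copper-catalysed propargylic etherification of a phenol with a tertiary propargylic chloride, in which DBU ionises the hydrogen-bonded 2-hydroxyl and the copper acetylide makes the tertiary carbon electrophilic enough for O-alkylation.

Step 5
Reactants: 10 4-(methoxymethoxy)-2-(2-methylbut-3-yn-2-yloxy)acetophenone
Product: 14 8-acetyl-5-(methoxymethoxy)-2,2-dimethyl-2H-chromene, via allenyl dienone 11 (not isolated), via allenyl phenol 12 (not isolated), via quinone methide 13 (not isolated)
Conditions: o-xylene, 140 °C
Reagents that add atoms: none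
Why: The aryl propargyl ether Claisen rearrangement ([3,3]) can deliver the allene only to C3, because the other ortho carbon bears the acetyl group, and enolisation, 1,5-hydrogen shift and oxa-6π electrocyclisation then close the dimethylpyran ring on ring B.

Step 6
Reactants: 14 8-acetyl-5-(methoxymethoxy)-2,2-dimethyl-2H-chromene
Product: 15 5-(methoxymethoxy)-2,2-dimethyl-8-[1-(trimethylsilyloxy)ethenyl]-2H-chromene
Conditions: LiN(SiMe3)2, THF, −78 °C; Me3SiCl, −78 to 0 °C; non-aqueous work-up, used crude
Reagents that add atoms: chlorotrimethylsilane, C[Si](C)(C)Cl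
Why: Kinetic enolisation of the methyl ketone, its only enolisable position, and O-silylation give the silyl enol ether under basic conditions that leave the MOM acetal and the chromene alkene untouched.

Step 7
Reactants: 15 5-(methoxymethoxy)-2,2-dimethyl-8-[1-(trimethylsilyloxy)ethenyl]-2H-chromene
Product: 16 8-(bromoacetyl)-5-(methoxymethoxy)-2,2-dimethyl-2H-chromene (fragment 2)
Conditions: N-bromosuccinimide, THF, −78 °C
Reagents that add atoms: N-bromosuccinimide, O=C1CCC(=O)N1Br
Why: Electrophilic bromination of the silyl enol ether, by far the most electron-rich alkene present, gives the α-bromoketone at low temperature without free HBr, so the chromene double bond, the arene and the acetal should be spared.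

Step 8
Reactants: 6 2-hydroxy-4,6-bis(methoxymethoxy)-3,5-bis(3-methylbut-2-enyl)benzaldehyde; 16 8-(bromoacetyl)-5-(methoxymethoxy)-2,2-dimethyl-2H-chromene
Product: 17 2-{2-[5-(methoxymethoxy)-2,2-dimethyl-2H-chromen-8-yl]-2-oxoethoxy}-4,6-bis(methoxymethoxy)-3,5-bis(3-methylbut-2-enyl)benzaldehyde
Conditions: K2CO3, DMF, 0 °C to rt
Reagents that add atoms: none
Why: Williamson ether synthesis, in which the phenoxide of 6 displaces the activated primary α-keto bromide quickly at or below room temperature and so forms O1–C2 before the slower base-mediated aldol (Rap–Stoermer benzofuran formation) can set in.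

Step 9
Reactants: 17 2-{2-[5-(methoxymethoxy)-2,2-dimethyl-2H-chromen-8-yl]-2-oxoethoxy}-4,6-bis(methoxymethoxy)-3,5-bis(3-methylbut-2-enyl)benzaldehyde
Product: 20 racemic 3-hydroxy-5,7-bis(methoxymethoxy)-3-[5-(methoxymethoxy)-2,2-dimethyl-2H-chromen-8-yl]-6,8-bis(3-methylbut-2-enyl)chroman-4-one, via Breslow enaminol 18 (not isolated), via triazolium alkoxide 19 (not isolated)
Conditions: 2-(pentafluorophenyl)-6,7-dihydro-5H-pyrrolo[2,1-c][1,2,4]triazol-2-ium tetrafluoroborate (20 mol %), Et3N (40 mol %), toluene, 40 °C, argon
Reagents that add atoms: none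
Why: The triazolylidene released by Et3N adds to the formyl carbon and a proton shift gives the Breslow enaminol 18, whose nucleophilic former formyl carbon attacks the tethered aryl ketone to form C3–C4; proton transfer in adduct 19 and loss of the carbene leave the C4 ketone and the C3 tertiary alcohol. The closest known reaction is the carbene-catalysed intramolecular crossed aldehyde–ketone benzoin of 2-(2-oxo-2-arylethoxy)benzaldehydes to 3-hydroxychroman-4-ones. Pyranone ring C closes in a 6-exo-trig mode. The new C3 stereocentre forms racemic under the achiral catalyst, and no control is needed because step 10 removes it. The step needs acyl-anion addition to win over aldol attack of the O–CH2–C(=O) methylene on the aldehyde and over aldehyde homo-coupling: the formyl group between two ortho oxygens is too hindered to dimerise, the ketone lies within six-ring reach, and the acidic pentafluorophenyl triazolium needs only a weak amine base that should not enolise the ketone appreciably. The small pentafluorophenyl carbene is chosen because the di-ortho-substituted, electron-rich aldehyde is the slow partner in forming 18.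

Step 10
Reactants: 20 racemic 3-hydroxy-5,7-bis(methoxymethoxy)-3-[5-(methoxymethoxy)-2,2-dimethyl-2H-chromen-8-yl]-6,8-bis(3-methylbut-2-enyl)chroman-4-one
Product: 22 5,7-bis(methoxymethoxy)-3-[5-(methoxymethoxy)-2,2-dimethyl-2H-chromen-8-yl]-6,8-bis(3-methylbut-2-enyl)chromen-4-one, via chlorosulfite ester 21 (not isolated)
Conditions: SOCl2, pyridine, CH2Cl2, −10 to 0 °C
Reagents that add atoms: none
Why: Dehydration through the chlorosulfite with pyridine-mediated elimination can give only the C2=C3 alkene, because the sole β-hydrogens are at C2 and the product is the conjugated aromatic 4-pyranone, while excess pyridine keeps HCl away from the prenyl, chromene and MOM groups.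

Step 11
Reactants: 22 5,7-bis(methoxymethoxy)-3-[5-(methoxymethoxy)-2,2-dimethyl-2H-chromen-8-yl]-6,8-bis(3-methylbut-2-enyl)chromen-4-one
Product: 23 Kanzonol L
Conditions: 3 M aq HCl, MeOH, 50 °C, stopped at full conversion
Reagents that add atoms: none
Why: Acid-catalysed acetal exchange with methanol removes the three MOM ethers as dimethoxymethane, and brief exposure at moderate temperature should keep the prenyl groups ortho to the freed phenols and the chromene alkene from cyclising or hydrating.

**Compound list**

1 | 2,4,6-trihydroxybenzaldehyde | O=Cc1c(O)cc(O)cc1O | starting material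
2 | prenyl bromide (1-bromo-3-methylbut-2-ene) | CC(C)=CCBr | starting material
3 | 2,4,6-trihydroxy-3-(3-methylbut-2-enyl)benzaldehyde | O=Cc1c(O)cc(O)c(CC=C(C)C)c1O | intermediate
4 | 2,4,6-trihydroxy-3,5-bis(3-methylbut-2-enyl)benzaldehyde | O=Cc1c(O)c(CC=C(C)C)c(O)c(CC=C(C)C)c1O | intermediate
5 | 2,6-dihydroxy-4-(methoxymethoxy)-3,5-bis(3-methylbut-2-enyl)benzaldehyde | O=Cc1c(O)c(CC=C(C)C)c(OCOC)c(CC=C(C)C)c1O | intermediate
6 | 2-hydroxy-4,6-bis(methoxymethoxy)-3,5-bis(3-methylbut-2-enyl)benzaldehyde | O=Cc1c(O)c(CC=C(C)C)c(OCOC)c(CC=C(C)C)c1OCOC | intermediate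
7 | 2,4-dihydroxyacetophenone | CC(=O)c1ccc(O)cc1O | starting material
8 | 2-hydroxy-4-(methoxymethoxy)acetophenone | CC(=O)c1ccc(OCOC)cc1O | intermediate
9 | 3-chloro-3-methylbut-1-yne | C#CC(C)(C)Cl | starting material
10 | 4-(methoxymethoxy)-2-(2-methylbut-3-yn-2-yloxy)acetophenone | CC(=O)c1ccc(OCOC)cc1OC(C)(C)C#C | intermediate
11 | racemic 2-acetyl-5-(methoxymethoxy)-6-(3-methylbuta-1,2-dienyl)cyclohexa-2,4-dien-1-one | CC(=O)C1=CC=C(OCOC)C(C=C=C(C)C)C1=O | intermediate
12 | 2-hydroxy-4-(methoxymethoxy)-3-(3-methylbuta-1,2-dienyl)acetophenone | CC(=O)c1ccc(OCOC)c(C=C=C(C)C)c1O | intermediate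
13 | (6Z)-2-acetyl-5-(methoxymethoxy)-6-(3-methylbut-2-enylidene)cyclohexa-2,4-dien-1-one | CC(=O)C1=CC=C(OCOC)/C(=C/C=C(C)C)C1=O | intermediate
14 | 8-acetyl-5-(methoxymethoxy)-2,2-dimethyl-2H-chromene | CC(=O)c1ccc(OCOC)c2c1OC(C)(C)C=C2 | intermediate
15 | 5-(methoxymethoxy)-2,2-dimethyl-8-[1-(trimethylsilyloxy)ethenyl]-2H-chromene | C=C(O[Si](C)(C)C)c1ccc(OCOC)c2c1OC(C)(C)C=C2 | intermediate
16 | 8-(bromoacetyl)-5-(methoxymethoxy)-2,2-dimethyl-2H-chromene | O=C(CBr)c1ccc(OCOC)c2c1OC(C)(C)C=C2 | intermediate
17 | 2-{2-[5-(methoxymethoxy)-2,2-dimethyl-2H-chromen-8-yl]-2-oxoethoxy}-4,6-bis(methoxymethoxy)-3,5-bis(3-methylbut-2-enyl)benzaldehyde | O=Cc1c(OCC(=O)c2ccc(OCOC)c3c2OC(C)(C)C=C3)c(CC=C(C)C)c(OCOC)c(CC=C(C)C)c1OCOC | intermediate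
18 | Breslow enaminol of 17 (formyl carbon bonded as C(OH)= to the 2-pentafluorophenyl-pyrrolotriazolylidene carbon) | OC(=C1N(c2c(F)c(F)c(F)c(F)c2F)N=C2CCCN12)c1c(OCC(=O)c2ccc(OCOC)c3c2OC(C)(C)C=C3)c(CC=C(C)C)c(OCOC)c(CC=C(C)C)c1OCOC | intermediate
19 | cyclised zwitterion: 3-hydroxychroman bearing at C4 an alkoxide and the triazolium ring (stereo undefined) | [O-]C1(c4[n+](-c5c(F)c(F)c(F)c(F)c5F)nc5CCCn45)c2c(OCOC)c(CC=C(C)C)c(OCOC)c(CC=C(C)C)c2OCC1(O)c1ccc(OCOC)c2c1OC(C)(C)C=C2 | intermediate
20 | racemic 3-hydroxy-5,7-bis(methoxymethoxy)-3-[5-(methoxymethoxy)-2,2-dimethyl-2H-chromen-8-yl]-6,8-bis(3-methylbut-2-enyl)chroman-4-one | O=C1c2c(OCOC)c(CC=C(C)C)c(OCOC)c(CC=C(C)C)c2OCC1(O)c1ccc(OCOC)c2c1OC(C)(C)C=C2 | intermediate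
21 | chlorosulfite ester of 20 at the C3 oxygen | O=C1c2c(OCOC)c(CC=C(C)C)c(OCOC)c(CC=C(C)C)c2OCC1(OS(=O)Cl)c1ccc(OCOC)c2c1OC(C)(C)C=C2 | intermediate
22 | 5,7-bis(methoxymethoxy)-3-[5-(methoxymethoxy)-2,2-dimethyl-2H-chromen-8-yl]-6,8-bis(3-methylbut-2-enyl)chromen-4-one | O=c1c(-c2ccc(OCOC)c3c2OC(C)(C)C=C3)coc2c(CC=C(C)C)c(OCOC)c(CC=C(C)C)c(OCOC)c12 | intermediate
23 | Kanzonol L, 5,7-dihydroxy-3-(5-hydroxy-2,2-dimethyl-2H-chromen-8-yl)-6,8-bis(3-methylbut-2-enyl)chromen-4-one | CC(C)=CCc1c(O)c(CC=C(C)C)c2occ(-c3ccc(O)c4c3OC(C)(C)C=C4)c(=O)c2c1O | target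

**Step count and risks**

Total steps: 11. Longest linear sequence: 9 steps (steps 3 to 11, from 7); the ring A branch needs 6 (steps 1, 2, 8 to 11).

Steps most likely to fail:

1. Step 9. The carbene may add too slowly to the formyl group flanked by two ortho oxygens, so that the Breslow intermediate does not build up and base-mediated aldol closure to a 2-aroylbenzofuran or simple return of 17 takes over. Fallback: setting out from 17, the C3–C4 bond would be made reductively. SmI2 (2.2 equiv) in THF with t-BuOH at −78 °C should couple the aldehyde and ketone carbonyls in an intramolecular pinacol reaction to the racemic cis-chromane-3,4-diol F1. Oxidation of its secondary benzylic C4 hydroxyl with 2-iodoxybenzoic acid in DMSO at room temperature, which cannot touch the tertiary C3 hydroxyl and does not cleave the glycol, comes back to the route at 20.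

2. Step 8. Alkylation of the hindered, hydrogen-bonded phenoxide may be slow enough that the product's activated methylene condenses with the neighbouring aldehyde under the carbonate base. Fallback: setting out from 16, HCO2Na in aqueous ethanol at 70 °C should give the formate ester F2, which is solvolysed in the same pot to the hydroxy ketone F3. Mitsunobu etherification of phenol 6 with F3 (PPh3, diisopropyl azodicarboxylate, THF, 0 °C to rt) then forms O1–C2 without any base and comes back to the route at 17.

3. Step 4. O-alkylation of the chelated ortho-phenoxide by the tertiary propargylic chloride may be sluggish, with loss of HCl from 9 consuming the electrophile. Fallback: setting out from 8, the dimethylpyran ring would be built without an O-alkylation. Heating with 3-methylbut-2-enal in pyridine at 140 °C (aldol-type C-alkylation at C3, the carbon between the two oxygens, then loss of water) should lead to the same quinone methide 13, whose oxa-6π electrocyclisation gives 14, where the route is rejoined; this detour makes no compound outside the list (F0).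

**Further compounds**

F1 | step 9 | racemic cis-5,7-bis(methoxymethoxy)-3-[5-(methoxymethoxy)-2,2-dimethyl-2H-chromen-8-yl]-6,8-bis(3-methylbut-2-enyl)chromane-3,4-diol (one enantiomer drawn) | O[C@@H]1c2c(OCOC)c(CC=C(C)C)c(OCOC)c(CC=C(C)C)c2OC[C@@]1(O)c1ccc(OCOC)c2c1OC(C)(C)C=C2
F2 | step 8 | 2-[5-(methoxymethoxy)-2,2-dimethyl-2H-chromen-8-yl]-2-oxoethyl formate | O=COCC(=O)c1ccc(OCOC)c2c1OC(C)(C)C=C2
F3 | step 8 | 2-hydroxy-1-[5-(methoxymethoxy)-2,2-dimethyl-2H-chromen-8-yl]ethanone | OCC(=O)c1ccc(OCOC)c2c1OC(C)(C)C=C2
F0 | step 4 | none | none
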